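The left-handed product is made by free catalyst, so we ask first how much free catalyst the impurity spares.

left-handed substrate 0.25 M; gas 52 mM (held); free catalyst 0.25 mM; impurity 0.19 mM; right-handed substrate 0.25 M; time 2.5 d

    partner + free catalyst + left-handed substrate → free catalyst + left-handed product (k1 = 0.33 L² mol⁻² s⁻¹)
    partner + free catalyst + right-handed substrate → free catalyst + right-handed product (k2 = 0.0029 L² mol⁻² s⁻¹)
    left-handed substrate ⇌ right-handed substrate (k3 = 5.5 × 10⁻⁵ s⁻¹)
    gas ⇌ partner, rate k4*(csat - [partner]) (k4 = 3.8 × 10⁻⁵ s⁻¹, csat = 52 mM)
    free catalyst + impurity → spent catalyst (k5 = 2.1 L mol⁻¹ s⁻¹)

- free catalyst is single-handed; left-handed substrate and right-handed substrate are mirror images of each other, charged as a racemate, each of them at the stated concentration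
- at the start none of partner is dissolved
- run time (flask): 2.5 d

- left-handed product at 2.5 d, in percent of the left-handed substrate and right-handed substrate together charged
- concentration of partner in solution at 2.5 d, in percent of saturation

1. In this flask, impurity and free catalyst destroy each other one to one. The impurity charge is 76.0% of the catalyst charge, so it is the limiting reagent of that step. That leaves 24.0% of the catalyst charge, the live share.

2. We reckon a time scale of about 0.0919 d for the loss, short against the 2.5 d run. So in our reckoning we use the live share for the whole run.

3. The live catalyst uses dissolved partner at a first-order rate of 0.428 d⁻¹, with left-handed substrate held at its charge. The gas refills partner at 3.28 d⁻¹. Since refilling is faster than use, we reckon that partner levels off at 88.5% of saturation, after a lag of 0.269 d.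

4. For the run time less that lag, we take step one as steady, with left-handed substrate still at its charge. We reckon 8.78% left-handed product, as a share of the two substrates together charged.

5. The forecast says “Treat the catalyst first” and gives 8.5% and 89.2%. Our product figure is higher, and our saturation is lower.

6. The simulation gives 8.47% and 89.2%. In this flask, free catalyst stands at 24.0% of its charge at 2.50 d, against the reckoned live share of 24.0%.

Take a neighbouring flask charged with 7.6 × 10⁻⁴ M of impurity, 3.04 times the catalyst charge. Its live share, reckoned the same way, is −204%, which is below zero. The subtraction turns round: free catalyst becomes the limiting reagent, and 67.1% of the impurity should remain. At 2.50 d, that flask holds free catalyst at 0% of its charge, impurity at 67.1% of its own charge, and left-handed product at 0.00504% of the two substrates together charged.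

(All constants are invented; what happens was integrated by code.)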